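**Two counts.** Each electrophile that reacts puts one nucleophile into target and one acid into solution, and no step destroys either count. Three dosed flasks show what this costs.

all flasks: electrophile 0.10 M; gas 34 mM (held); time 25 min

|  | nucleophile | remark |
|---|---|---|
| south | 0.0900 M (fed, over 25 min) | the fed solution adds 0.50 times the starting volume |
| north-west | 0.120 M (fed, over 25 min) | the fed solution adds 0.50 times the starting volume |
| west | 0.150 M (fed, over 25 min) | the fed solution adds 0.50 times the starting volume |

    electrophile + nucleophile ⇌ acid set free + target (K1 = 1.0, k1 = 7.3 /M/min)
    nucleophile + acid set free ⇌ protonated nucleophile, settled at all times (K2 = 1800 /M)
    acid set free + free base ⇌ salt of the base, settled at all times (K3 = 71 /M)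
    gas ⇌ free base, rate k4*(csat - [free base]) (k4 = 9.1 /min, csat = 34 mM)
    nucleophile + target ⇌ idle adduct, settled at all times (K5 = 6.9 /M)

- for target the idle adduct is counted in
- charges are per starting volume, the dose included; the dosed solution carries all of it
- at the start none of free base is dissolved
- run time (south): 25 min

- part of the electrophile that has reacted at the end, south
- part of the electrophile that has reacted at the end, north-west
- part of the electrophile that has reacted at the end, west
- what raising the concentration of nucleophile from its lowest to its highest value here does to the part of the electrophile that has reacted (changes below 5 percentage points count as none) (no change / it falls / it rises)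

**The line.** Let x be the electrophile reacted and D the nucleophile dosed. Let N, P, A, H and S be the free nucleophile, protonated nucleophile, idle adduct, acid set free and salt of the base, all per starting volume. Nucleophile counts D = x + N + P + A, and acid counts x = H + P + S. Removing P gives x = 0.5(D + H + S − N − A). Taking the full charge over 2, as a part of the electrophile charged, gives 45.0% in south: the half-dose line. North-west stands at 60.0% and west at 75.0%.

**Upper bound.** In south the nucleophile, charged at less than the electrophile, is the limiting reagent, so the charge allows 90.0%. The balance of the first step is tighter. Free base refills with a half-life of 0.0762 min, far shorter than the dose, so it is taken at saturation, and free acid and salt together are 3.41 times free acid. With electrophile over target at 1.22, taken at the line, balance needs 3.15 mM of free nucleophile. South's ceiling, as an estimate, is then 52.5%.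

**Lower bound.** Take the forward rate as equal to the dose rate, with electrophile at the line, and drop H and S. Free nucleophile is then put at 8.97 mM. With its adduct, south's floor, as an estimate, is 36.9%.

**West.** The same steps, with a ratio of 0.333, give a ceiling of 75.9% and a floor of 41.8%. The two brackets overlap. The lines, though, climb by 30 percentage points against a mark of 5 points, so this reckoning expects a rise.

**The forecast.** It gave 45%, 56% and 67% with the verdict "it rises", south's and west's figures lying inside their own brackets, and said: “Conversion rises with nucleophile charge”.

**The flask.** South ends at 45.4%, north-west at 57.0% and west at 67.4%, so the verdict on the part reacted is "it rises", with a change of 22 points. West keeps 12.5% of its nucleophile free at the end. Its line stands 7.6 points above the flask, so H + S − N − A is negative in west. South's line stands 0.40 points below its flask, so that sum is slightly positive in south.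

**A neighbour.** Charged with 0.25 M of electrophile, a flask otherwise like west has a line at 30.0%. It reaches 32.9%, above its line.

(The constants used here stand for no real mixture.)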